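The route rests on cleaving the C9–C10 bond (ring B) together with the C4–C5 bond (ring A), which unfolds the decalin into an achiral (2Z,6E)-farnesyl tetramethoxybenzene. One enantioselective proton-initiated cationic bicyclization with a chiral binaphthol·SnCl4 acid refolds the chain and sets both rings and three stereocentres: the 6E olefin gives the trans C5/C10 fusion, the 2Z olefin becomes the axial C9–CH2Ar bond anti to the C10 methyl, and proton loss from C7 leaves the C7=C8 olefin. The feature exploited is the methyl-bearing quaternary C10 between C5 and the axially substituted C9 of trans-fused rings A and B. The arene is then unmasked via its dihydroxyquinone and monosulfated on one of two rotationally equivalent outer hydroxyls.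

Key step: step 3

Numbering: drimane numbering for the decalin (C4 the gem-dimethyl carbon, C5 the ring-fusion CH, C7=C8 the olefin, C9 the CH bearing C11H2–aryl, C10 the methyl-bearing ring-fusion carbon); aryl carbons are primed, C1′ carrying C11 and C4′ the ring hydrogen; Dr = [(1R,4aS,8aS)-2,5,5,8a-tetramethyl-1,4,4a,5,6,7,8,8a-octahydronaphthalen-1-yl]methyl.

Assumption: geometrically pure (2Z,6E)-farnesol is taken as a purchasable terpene alcohol, and the target is taken as the free aryl hydrogen sulfate as drawn, liberated from its salt by cold ion exchange and kept cold in dilute solution.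

Step 1
Reactants: 1 (2Z,6E)-farnesol [(2Z,6E)-3,7,11-trimethyldodeca-2,6,10-trien-1-ol]
Product: 2 (2Z,6E)-farnesyl bromide [(2Z,6E)-1-bromo-3,7,11-trimethyldodeca-2,6,10-triene]
Conditions: PBr3 (0.4 equiv), Et2O, −10 °C, dark; used at once
Reagents that add atoms: phosphorus tribromide, BrP(Br)Br
Why: Bromination of a primary allylic alcohol with PBr3 runs through a phosphite ester that bromide displaces at C1 in an SN2 reaction, which at low temperature should keep the 2Z and 6E geometries, and no stereocentre is formed.

Step 2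
Reactants: 3 1,2,4,5-tetramethoxybenzene; 2 (2Z,6E)-farnesyl bromide
Product: 5 1,2,4,5-tetramethoxy-3-[(2Z,6E)-3,7,11-trimethyldodeca-2,6,10-trien-1-yl]benzene, via 2,3,5,6-tetramethoxyphenyllithium 4 (not isolated)
Conditions: n-BuLi, THF, 0 °C to rt; then CuBr·SMe2 (10 mol%), 2, −78 to 0 °C
Reagents that add atoms: none
Why: Directed ortho-metalation of 3 between two methoxy groups gives 4, and its copper-catalysed allylic substitution at the unhindered primary carbon of 2 (SN2 rather than SN2′ for a γ,γ-disubstituted allyl bromide) should join the fragments with the 2Z olefin intact, no stereocentre being formed.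

Step 3
Reactants: 5 1,2,4,5-tetramethoxy-3-[(2Z,6E)-3,7,11-trimethyldodeca-2,6,10-trien-1-yl]benzene
Product: 6 1,2,4,5-tetramethoxy-3-Dr-benzene [(5S,9R,10S)-drim-7-ene carrying the 2,3,5,6-tetramethoxyphenyl group on C11]
Conditions: (R)-2-(2-fluorobenzyloxy)-2′-hydroxy-1,1′-binaphthyl·SnCl4 (2 equiv), toluene, −78 °C, 2–3 d; AgNO3–SiO2 chromatography
Reagents that add atoms: none
Why: The SnCl4-acidified phenolic proton of the chiral binaphthol adds to C3 of the terminal olefin, the C4 cation is captured by C5 of the 6E olefin, the C10 cation by C9 of the 2Z olefin, and the C8 cation loses the axial C7 proton. The closest known reaction type is the enantioselective proton-initiated polyene cyclization of polyprenyl arenes by Lewis acid-assisted chiral Brønsted acids. Ring A (C4–C5) and ring B (C9–C10) each close in a 6-endo-trig mode through chair-like transition states. The trans C5/C10 fusion follows from antiperiplanar addition across the 6E olefin, the C9 configuration from the 2Z geometry, which places CH2Ar axial and anti to the C10 methyl, and the absolute sense from the (R)-configured acid, which in this reagent family leads to the (5S,10S) series. The step needs initiation at the terminal olefin only (the least hindered one), no capture of the C8 cation by the arene (both ortho carbons are substituted and the flanking oxygens are methyl ethers), and proton loss towards C7, which is favoured because the C9–H bond is equatorial and orthogonal to the empty orbital while an exocyclic olefin would be reprotonated by the acid.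

Step 4
Reactants: 6 1,2,4,5-tetramethoxy-3-Dr-benzene
Product: 7 2,5-dimethoxy-3-Dr-cyclohexa-2,5-diene-1,4-dione
Conditions: (NH4)2Ce(NO3)6 (2.5 equiv), MeCN/H2O, 0 °C
Reagents that add atoms: water, O
Why: Oxidative demethylation of a para-dimethoxyarene by (NH4)2Ce(NO3)6 proceeds by two one-electron oxidations with water adding at the ipso carbons, and because the arene is symmetric about its C1′–C4′ axis either para pair leads to the same para-quinone 7, the stereocentres and the hindered C7=C8 olefin being left alone.

Step 5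
Reactants: 7 2,5-dimethoxy-3-Dr-cyclohexa-2,5-diene-1,4-dione
Product: 9 2,5-dihydroxy-3-Dr-cyclohexa-2,5-diene-1,4-dione, via disodium salt 8 (not isolated)
Conditions: NaOH (2 M aq), THF/MeOH, 40 °C, Ar; then 1 M HCl, 0 °C
Reagents that add atoms: sodium hydroxide, [Na+].[OH-]
Why: Both methoxy groups of 7 are vinylogous esters, so hydroxide replaces them by conjugate addition–elimination (vinylogous saponification) and the stable dianion 8 is protonated only briefly in the cold, which leaves the olefin and the stereocentres untouched.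

Step 6
Reactants: 9 2,5-dihydroxy-3-Dr-cyclohexa-2,5-diene-1,4-dione
Product: 12 2,4,5-trihydroxy-3-Dr-phenyl hydrogen sulfate (the target), via tetrol 10 (not isolated), via pyridinium sulfate 11 (not isolated)
Conditions: Na2S2O4, EtOAc/H2O, Ar, rt; then SO3·pyridine (0.9 equiv), pyridine, −20 to 0 °C, Ar; then Dowex 50W (H+ form), MeOH/H2O, 0 °C
Reagents that add atoms: sulfur trioxide pyridine complex, [O-]S(=O)(=O)[n+]1ccccc1
Why: Dithionite reduction of the quinone gives tetrol 10, whose two outer hydroxyls (at C3′ and C5′) are interchanged by rotation about the C11–C1′ bond and are much less hindered than the two inner ones flanking the benzylic carbon, so that O-sulfation of a phenol with a slight deficit of SO3·pyridine should give the one monosulfate, with no stereocentre involved.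

Compound list
1 | (2Z,6E)-farnesol, (2Z,6E)-3,7,11-trimethyldodeca-2,6,10-trien-1-ol | CC(C)=CCC/C(C)=C/CC/C(C)=C\CO | starting material
2 | (2Z,6E)-farnesyl bromide, (2Z,6E)-1-bromo-3,7,11-trimethyldodeca-2,6,10-triene | CC(C)=CCC/C(C)=C/CC/C(C)=C\CBr | intermediate
3 | 1,2,4,5-tetramethoxybenzene | COc1cc(OC)c(OC)cc1OC | starting material
4 | 2,3,5,6-tetramethoxyphenyllithium | [Li]c1c(OC)c(OC)cc(OC)c1OC | intermediate
5 | 1,2,4,5-tetramethoxy-3-[(2Z,6E)-3,7,11-trimethyldodeca-2,6,10-trien-1-yl]benzene | CC(C)=CCC/C(C)=C/CC/C(C)=C\Cc1c(OC)c(OC)cc(OC)c1OC | intermediate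
6 | 1,2,4,5-tetramethoxy-3-{[(1R,4aS,8aS)-2,5,5,8a-tetramethyl-1,4,4a,5,6,7,8,8a-octahydronaphthalen-1-yl]methyl}benzene | CC1=CC[C@H]2C(C)(C)CCC[C@]2(C)[C@@H]1Cc1c(OC)c(OC)cc(OC)c1OC | intermediate
7 | 2,5-dimethoxy-3-{[(1R,4aS,8aS)-2,5,5,8a-tetramethyl-1,4,4a,5,6,7,8,8a-octahydronaphthalen-1-yl]methyl}cyclohexa-2,5-diene-1,4-dione | CC1=CC[C@H]2C(C)(C)CCC[C@]2(C)[C@@H]1CC1=C(OC)C(=O)C=C(OC)C1=O | intermediate
8 | disodium salt of 9 (quinone bis-enolate) | CC1=CC[C@H]2C(C)(C)CCC[C@]2(C)[C@@H]1CC1=C([O-])C(=O)C=C([O-])C1=O.[Na+].[Na+] | intermediate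
9 | 2,5-dihydroxy-3-{[(1R,4aS,8aS)-2,5,5,8a-tetramethyl-1,4,4a,5,6,7,8,8a-octahydronaphthalen-1-yl]methyl}cyclohexa-2,5-diene-1,4-dione | CC1=CC[C@H]2C(C)(C)CCC[C@]2(C)[C@@H]1CC1=C(O)C(=O)C=C(O)C1=O | intermediate
10 | 3-{[(1R,4aS,8aS)-2,5,5,8a-tetramethyl-1,4,4a,5,6,7,8,8a-octahydronaphthalen-1-yl]methyl}benzene-1,2,4,5-tetrol | CC1=CC[C@H]2C(C)(C)CCC[C@]2(C)[C@@H]1Cc1c(O)c(O)cc(O)c1O | intermediate
11 | pyridinium 2,4,5-trihydroxy-3-{[(1R,4aS,8aS)-2,5,5,8a-tetramethyl-1,4,4a,5,6,7,8,8a-octahydronaphthalen-1-yl]methyl}phenyl sulfate | CC1=CC[C@H]2C(C)(C)CCC[C@]2(C)[C@@H]1Cc1c(O)c(O)cc(OS(=O)(=O)[O-])c1O.c1cc[nH+]cc1 | intermediate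
12 | 2,4,5-trihydroxy-3-{[(1R,4aS,8aS)-2,5,5,8a-tetramethyl-1,4,4a,5,6,7,8,8a-octahydronaphthalen-1-yl]methyl}phenyl hydrogen sulfate | CC1=CC[C@H]2C(C)(C)CCC[C@]2(C)[C@@H]1Cc1c(O)c(O)cc(OS(=O)(=O)O)c1O | target

Total step count: 6. Longest linear sequence: 6 steps (1 to 12 by way of 2, 5, 6, 7 and 9); arene 3 enters in step 2.

Steps most likely to fail

Step 3. After closure of ring A the C10 cation may lose a proton faster than the 2Z olefin can capture it, because that olefin has to carry CH2Ar axially in the chair, so monocyclic olefins build up. The chelating dimethoxyarene may also tie up part of the tin acid. The fallback is a stepwise cyclization that sets out from 5. The chiral acid is used only to close ring A and to set C5, which should give 1,2,4,5-tetramethoxy-3-{(2Z)-5-[(1S)-2,2-dimethyl-6-methylidenecyclohexyl]-3-methylpent-2-en-1-yl}benzene F1 (its endocyclic olefin isomer leads to the same cation). Isolated F1 is then treated with the achiral acid pair CF3CO2H/SnCl4 in CH2Cl2 at −78 °C, which re-forms the C10 cation and closes ring B through the C9–C10 bond under control of C5 and of the 2Z olefin. This comes back to the route at 6.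

Step 6. Sulfation may run on to the second outer hydroxyl or touch an inner one, and the tetrol may be reoxidised by traces of air before it is sulfated. The fallback moves the sulfation to the quinone oxidation level, where only one acidic hydroxyl is unhindered, and sets out from 9. By analogy with the O-sulfonylation of hydroxyquinones, 2,2,2-trichloroethyl chlorosulfate (1 equiv, 2,6-lutidine, CH2Cl2, −40 °C) should give 4-hydroxy-3,6-dioxo-5-Dr-cyclohexa-1,4-dien-1-yl 2,2,2-trichloroethyl sulfate F2. Zn dust and HCO2NH4 in MeOH then reduce the quinone and cleave the trichloroethyl group to give ammonium 2,4,5-trihydroxy-3-Dr-phenyl sulfate F3. Cold ion exchange as in step 6 comes back to the route at 12.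

Step 4. The aryl radical cation may be diverted by the neighbouring trisubstituted olefin or by benzylic C–H oxidation before water traps it. The fallback is electrochemical and sets out from 6. Anodic oxidation in methanolic KOH (Pt anode, undivided cell, 0 °C) should give the quinone bisketal 1,3,3,4,6,6-hexamethoxy-2-Dr-cyclohexa-1,4-diene F4. Its two ketals are hydrolysed with dilute aqueous acetic acid at rt, which comes back to the route at 7.

Further compounds
F1 | step 3 | 1,2,4,5-tetramethoxy-3-{(2Z)-5-[(1S)-2,2-dimethyl-6-methylidenecyclohexyl]-3-methylpent-2-en-1-yl}benzene | COc1cc(OC)c(OC)c(C/C=C(C)\CC[C@@H]2C(=C)CCCC2(C)C)c1OC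
F2 | step 6 | 4-hydroxy-3,6-dioxo-5-{[(1R,4aS,8aS)-2,5,5,8a-tetramethyl-1,4,4a,5,6,7,8,8a-octahydronaphthalen-1-yl]methyl}cyclohexa-1,4-dien-1-yl 2,2,2-trichloroethyl sulfate | CC1=CC[C@H]2C(C)(C)CCC[C@]2(C)[C@@H]1CC1=C(O)C(=O)C=C(OS(=O)(=O)OCC(Cl)(Cl)Cl)C1=O
F3 | step 6 | ammonium 2,4,5-trihydroxy-3-{[(1R,4aS,8aS)-2,5,5,8a-tetramethyl-1,4,4a,5,6,7,8,8a-octahydronaphthalen-1-yl]methyl}phenyl sulfate | CC1=CC[C@H]2C(C)(C)CCC[C@]2(C)[C@@H]1Cc1c(O)c(O)cc(OS(=O)(=O)[O-])c1O.[NH4+]
F4 | step 4 | 1,3,3,4,6,6-hexamethoxy-2-{[(1R,4aS,8aS)-2,5,5,8a-tetramethyl-1,4,4a,5,6,7,8,8a-octahydronaphthalen-1-yl]methyl}cyclohexa-1,4-diene | CC1=CC[C@H]2C(C)(C)CCC[C@]2(C)[C@@H]1CC1=C(OC)C(OC)(OC)C=C(OC)C1(OC)OC
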